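(The readings come from a simulation for substances that don't exist, noise included.)

The target in these flasks is perishable: once made it decays, so what you find at the end is what was made, thinned according to how long it has stood.

| flask | starting material | reagent | remark | time |
|---|---|---|---|---|
| dusk | 0.050 M | 0.0475 M | run made earlier |  |
| winter | 0.050 M | 0.024 M | run made earlier |  |
| midnight | 0.050 M | 0.036 M | run made earlier |  |
| elm | 0.050 M (fed, over 2.0 h) | 0.0475 M | all else is in the flask from the start; the feed brings no volume worth counting | 3.0 h |
| oak | 0.050 M | 0.0475 M | everything together at the start | 3.0 h |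
| ash | 0.050 M | 0.0475 M (fed, over 2.0 h) | all else is in the flask from the start; the feed brings no volume worth counting | 3.0 h |
| larch | 0.050 M (in portions, 3, over 2.0 h) | 0.0475 M | first portion at the start, last at 2.0 h | 3.0 h |

- dusk (time / h: target / %): 0.250: 52.6; 0.333: 55.3; 0.500: 58.1; 0.833: 62.9; 1.33: 58.6; 2.00: 53.1; 3.00: 43.6
- winter (time / h: target / %): 0.500: 32.0; 1.00: 32.1; 1.50: 31.1; 2.00: 29.3; 2.50: 22.4; 3.00: 23.3; 4.00: 19.4
- midnight (time / h: target / %): 0.500: 47.4; 1.00: 50.6; 1.50: 46.3; 2.00: 41.3; 2.50: 37.0; 3.00: 33.3; 4.00: 26.0

(each reading ± 1 percentage point)



1. the flask with the highest amount of target, in percent of the starting material charged ("all alike" if they lie within 1.5 percentage points) (elm / oak / ash / larch / all alike)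
2. final target, as a percentage of the starting material charged, in elm
3. final target, as a percentage of the starting material charged, in oak
4. final target, as a percentage of the starting material charged, in ash
5. final target, as a percentage of the starting material charged, in larch

Climb the ladder of times. On the first rung sits the coupling: dusk, charged like oak, already reads 52.6% of target at 0.250 h and peaks near 62.9% at 0.833 h. The next rung is the dosing time 2.0 h, longer, so I take target in a fed flask to be born roughly as the feed arrives. The top rung is the target's lifetime τ, the time in which a standing amount falls by a factor e, which the midnight tail puts at 4.32 h, as a reading, longer than the feed. So target amount P = M exp(−a/τ), where M is the target ever made and a its mean age.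

Dusk's 43.6% at 3.00 h, with age 2.75 h, has survival 52.9%, so M is 82.4%. My own reckoning holds M there and gives each dosed flask the age 2.00 h, which yields 51.9% for elm, ash and larch alike.

The forecast, close to this, says all alike: 51% for elm, 44% for oak, 51% for ash, 50% for larch, on the ground that “Dosing mainly makes the target younger at 3 h.”

The flasks give 51.2% in elm, 42.6% in oak, 42.5% in ash and 49.4% in larch, so elm stands highest.

    starting material + reagent → target, rate k1*[starting material]*[reagent]^1.5 (k = 0.177 L¹·⁵ mol⁻¹·⁵ s⁻¹)
    2 starting material → homo dimer (k = 0.00126 L mol⁻¹ s⁻¹)
    target → over-reaction product (k = 7.30 × 10⁻⁵ s⁻¹)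

Turned round, the rule reads age from the end state as a = τ ln((P+O)/P), with O the over-reaction product. Reckoned with τ kept at the midnight reading of 4.32 h, ash gives 1.90 h and elm 2.00 h; another τ would scale both ages by the same factor, so the two flasks part in M, 66.0% against 81.3%. The homo dimer step is the largest single effect on that gap: struck out, elm minus ash goes from 8.7 percentage points to −1.6 points. The neighbour of elm with 0.030 M of starting material, reckoned with the same read τ, has age 1.93 h and M 96.3%, and ends at 61.6%.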